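**Retrosynthetic overview**

1. The target, (S)-5,7-dihydroxy-4-phenyl-8-(3-phenylpropanoyl)chroman-2-one, goes back by debenzylation to its 5,7-dibenzyl ether, and that by C8 Friedel–Crafts acylation to (S)-5,7-bis(benzyloxy)-4-phenylchroman-2-one.
2. Key disconnection: the lactone ester C–O bond (O1–C2), opened together with C4–H, leads to the achiral 5,7-bis(benzyloxy)-4-phenyl-2H-chromen-2-ol. Forward, a chiral carbene turns this lactol into the lactone; the proton delivered to C4 sets the S centre as the ester bond closes the ring.
3. The lactol goes back to 3,5-bis(benzyloxy)phenol and 3-phenylprop-2-ynal (aryl–C4 bond by conjugate addition, then hemiacetal closure).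
4. Ring order: the arene is bought; the pyran ring is made first as a hemiacetal and re-formed as the six-membered lactone in the key step; the acyl side chain and deprotection come last.

Assumption: the three starting materials are bought as such, and the (5aR,10bS) antipode of the triazolium salt is taken to give the 4S lactone; if the first run shows the opposite sense, the (5aS,10bR) salt is used and nothing else changes.

**Route**

Step 1
Reactants: 1 3,5-bis(benzyloxy)phenol; 2 3-phenylprop-2-ynal
Product: 4 5,7-bis(benzyloxy)-4-phenyl-2H-chromen-2-ol (racemic at C2), via ring-opened (Z)-enal 3 (not isolated)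
Conditions: (S)-2-[diphenyl(trimethylsilyloxy)methyl]pyrrolidine (20 mol%), PhCO2H (20 mol%), 2 (1.1 equiv), toluene, 0 °C to rt; aq. NH4Cl work-up
Reagents that add atoms: none
Why: Iminium activation of ynal 2 by the bulky secondary amine (too hindered for irreversible aza-Michael addition) lets the carbon ortho to the hydroxyl of phenol 1 add to the β-carbon (Friedel–Crafts-type conjugate addition), and enal 3 is drained as the six-membered hemiacetal 4; the C2 hemiacetal centre forms as a racemate and is erased in step 2.

Step 2
Reactants: 4 5,7-bis(benzyloxy)-4-phenyl-2H-chromen-2-ol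
Product: 7 (S)-5,7-bis(benzyloxy)-4-phenylchroman-2-one, via Breslow intermediate 5 (not isolated), via acyl azolium 6 (not isolated)
Conditions: (5aR,10bS)-2-mesityl-5a,10b-dihydro-4H,6H-indeno[2,1-b][1,2,4]triazolo[4,3-d][1,4]oxazin-2-ium chloride (10 mol%), diisopropylethylamine (20 mol%), toluene, 4 Å molecular sieves, 35 °C, argon
Reagents that add atoms: none
Why: Proposed new method: enantioselective carbene-catalysed redox lactonisation of a 4-aryl-2H-chromen-2-ol — lactol 4 reacts through the small equilibrium share of its ring-chain tautomer (the hydroxy-enal numbered 3 in step 1), the triazolylidene adds to that aldehyde to give Breslow intermediate 5, whose fully substituted β-carbon is too hindered for carbon–carbon bond formation and is instead protonated (proton relayed by the ammonium salt or the phenol) on the face left open by the aminoindane wall of the catalyst, which sets C4 as S, and the resulting acyl azolium 6 is captured by the only free phenol so that the ester C–O bond closes the ring and releases the carbene; the closest known reactions are the achiral carbene-catalysed redox lactonisation of 2-hydroxycinnamaldehydes to dihydrocoumarins and the enantioselective carbene-catalysed β-protonation/esterification of β-alkyl-β-aryl enals with external alcohols.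

Step 3
Reactants: 7 (S)-5,7-bis(benzyloxy)-4-phenylchroman-2-one; 8 3-phenylpropanoic acid
Product: 10 (S)-5,7-bis(benzyloxy)-4-phenyl-8-(3-phenylpropanoyl)chroman-2-one, via mixed anhydride 9 (not isolated)
Conditions: 8 (1.5 equiv), trifluoroacetic anhydride (2.0 equiv), H3PO4 (85%, 10 mol%), CH2Cl2, 0 °C to rt
Reagents that add atoms: none
Why: Friedel–Crafts acylation by mixed anhydride 9 goes to C8, which is para to the C5 ether oxygen and flanked by only one freely rotating benzyloxy group, whereas C6 is squeezed between two benzyloxy groups and is para only to the weakly donating lactone oxygen; the mild acid leaves the lactone, the benzyl ethers and the C4 centre untouched.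

Step 4
Reactants: 10 (S)-5,7-bis(benzyloxy)-4-phenyl-8-(3-phenylpropanoyl)chroman-2-one
Product: 11 (S)-5,7-dihydroxy-4-phenyl-8-(3-phenylpropanoyl)chroman-2-one
Conditions: H2 (1 atm), Pd/C (10 wt% palladium on carbon), EtOAc, rt
Reagents that add atoms: none
Why: Hydrogenolysis of the two aryl benzyl ethers under neutral conditions; the hydrogen-bonded aryl ketone, the lactone and C4 (no heteroatom on that carbon) are inert, and without acid or base the lactone cannot open and re-close onto the freed C5 hydroxyl.

**Compound list**

1 | 3,5-bis(benzyloxy)phenol | Oc1cc(OCc2ccccc2)cc(OCc2ccccc2)c1 | starting material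
2 | 3-phenylprop-2-ynal | O=CC#Cc1ccccc1 | starting material
3 | (Z)-3-[2,4-bis(benzyloxy)-6-hydroxyphenyl]-3-phenylprop-2-enal | O=C/C=C(/c1ccccc1)c1c(O)cc(OCc2ccccc2)cc1OCc1ccccc1 | intermediate
4 | (2RS)-5,7-bis(benzyloxy)-4-phenyl-2H-chromen-2-ol | OC1C=C(c2ccccc2)c2c(OCc3ccccc3)cc(OCc3ccccc3)cc2O1 | intermediate
5 | Breslow intermediate: (5aR,10bS)-1-{(Z)-3-[2,4-bis(benzyloxy)-6-hydroxyphenyl]-1-hydroxy-3-phenylprop-2-en-1-ylidene}-2-mesityl-1,2,5a,10b-tetrahydro-4H,6H-indeno[2,1-b][1,2,4]triazolo[4,3-d][1,4]oxazine (enol C=C geometry not defined) | OC(/C=C(/c1ccccc1)c1c(O)cc(OCc2ccccc2)cc1OCc1ccccc1)=C1N(c2c(C)cc(C)cc2C)N=C2CO[C@@H]3Cc4ccccc4[C@@H]3N12 | intermediate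
6 | acyl azolium: (5aR,10bS)-1-[(3S)-3-(2,4-bis(benzyloxy)-6-hydroxyphenyl)-3-phenylpropanoyl]-2-mesityl-5a,10b-dihydro-4H,6H-indeno[2,1-b][1,2,4]triazolo[4,3-d][1,4]oxazin-2-ium | O=C(C[C@@H](c1ccccc1)c1c(O)cc(OCc2ccccc2)cc1OCc1ccccc1)c1n2c(n[n+]1-c1c(C)cc(C)cc1C)CO[C@@H]1Cc3ccccc3[C@H]21 | intermediate
7 | (S)-5,7-bis(benzyloxy)-4-phenylchroman-2-one | O=C1C[C@@H](c2ccccc2)c2c(OCc3ccccc3)cc(OCc3ccccc3)cc2O1 | intermediate
8 | 3-phenylpropanoic acid | OC(=O)CCc1ccccc1 | starting material
9 | 3-phenylpropanoic trifluoroacetic anhydride | O=C(CCc1ccccc1)OC(=O)C(F)(F)F | intermediate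
10 | (S)-5,7-bis(benzyloxy)-4-phenyl-8-(3-phenylpropanoyl)chroman-2-one | O=C1C[C@@H](c2ccccc2)c2c(OCc3ccccc3)cc(OCc3ccccc3)c(C(=O)CCc3ccccc3)c2O1 | intermediate
11 | (S)-5,7-dihydroxy-4-phenyl-8-(3-phenylpropanoyl)chroman-2-one | O=C1C[C@@H](c2ccccc2)c2c(O)cc(O)c(C(=O)CCc3ccccc3)c2O1 | target

**Step count and risks**

Total steps: 4. Longest linear sequence: 4 (1 → 4 → 7 → 10 → 11).

The three steps most likely to fail:

Step 2 (the proposed new step). The β-protonation may be slow or poorly face-selective for a β,β-diaryl enal, and traces of air would oxidise the lactol to the coumarin. Lactone 7 is expected to be crystalline, so a modest ee could be raised by recrystallisation. If the step fails, known chemistry replaces it. Setting out from 1, Pd(OAc)2 (5 mol%) and NaOAc in HCO2H at rt with ethyl prop-2-ynoate give 5,7-bis(benzyloxy)-2H-chromen-2-one F2. Rhodium-catalysed asymmetric conjugate addition of phenylboronic acid (Rh(acac)(C2H4)2, (S)-SEGPHOS, dioxane–water 10:1, 60 °C) then delivers 7, where the route is rejoined. The (R)-ligand is known to give (R)-4-arylchroman-2-ones, and the priorities at C4 are the same here.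

Step 1. This combination of phenol and ynal has little precedent: O-addition of the phenol, carbon attack at C4 of the phenol (para to the hydroxyl, which cannot close to the lactol), amine loss by aza-Michael addition, or a second phenol adding to the product could compete. The fallback sets out from 1: the same Pd(OAc)2/NaOAc/HCO2H coupling, now with ethyl 3-phenylprop-2-ynoate, gives 5,7-bis(benzyloxy)-4-phenyl-2H-chromen-2-one F1. Diisobutylaluminium hydride (1.1 equiv, toluene, −78 °C) reduces the lactone to the lactol and rejoins the route at 4.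

Step 3. The C8-over-C6 preference rests on steric and electronic argument and on analogy with 5,7-dialkoxychroman systems, and the acid may loosen a benzyl ether. The fallback sets out from 7: N-bromosuccinimide (1.05 equiv, MeCN, 0 °C) gives (S)-8-bromo-5,7-bis(benzyloxy)-4-phenylchroman-2-one F3, whose site is proven by NOE before going on. Carbonylative Negishi coupling with (2-phenylethyl)zinc bromide under CO (1 atm) with Pd(PPh3)4 in THF at 50 °C installs the ketone without acid and rejoins the route at 10.

**Further compounds**

F1 | step 1 | 5,7-bis(benzyloxy)-4-phenyl-2H-chromen-2-one | O=C1C=C(c2ccccc2)c2c(OCc3ccccc3)cc(OCc3ccccc3)cc2O1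
F2 | step 2 | 5,7-bis(benzyloxy)-2H-chromen-2-one | O=C1C=Cc2c(OCc3ccccc3)cc(OCc3ccccc3)cc2O1
F3 | step 3 | (S)-8-bromo-5,7-bis(benzyloxy)-4-phenylchroman-2-one | O=C1C[C@@H](c2ccccc2)c2c(OCc3ccccc3)cc(OCc3ccccc3)c(Br)c2O1
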